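**Retrosynthetic overview**
1. Feature: ring A of the chroman is a masked 4-methoxyphenol. C6–OMe lies para to the C8a–O1 oxygen, the C7 and C8 oxygens sit between them, and C5 bears hydrogen.
2. Ring A is cut at C5–C6, C4a–C8a and C8–C8a into chromium carbene 26 (carbene carbon = C6, Cα = C7 with O-benzyl, Cβ = C8 with OMe), one CO (= C8a) and terminal alkyne 16 (= C4a and C5), which already carries C3, C2 and ring B.
3. Ring C (pyran) is closed afterwards at O1–C2 by Mitsunobu etherification of the new C8a phenol; the ring B quinone is released last from a dibenzyl hydroquinone.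
4. Alkyne 16: C3 is set by Evans propargylation of the ring B arylacetyl imide, ring B coming from 2,3-dimethoxyphenol. Carbene 26: from methyl (benzyloxy)acetate through 2-(benzyloxy)-3-methoxyacryloyl chloride and Na2Cr(CO)5, so the C7/C8 oxygen pattern is fixed by the skeleton and not by a regioselective lithiation.
5. Ring order: ring B (bought arene, carried as hydroquinone ether), then ring A (benzannulation), then ring C (etherification), then the quinone.

Key step: step 14

Assumption: step 10 is taken to give the 2Z enol ether (methoxy trans to the ester carbonyl); the 2E isomer would serve as well, because this geometry is erased when C8 becomes aromatic in step 14.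

**Route**

Step 1
Reactants: 1 2,3-dimethoxyphenol
Product: 2 2,3-dimethoxy-1,4-benzoquinone
Conditions: ON(SO3K)2 (Fremy's salt, 2.2 equiv), KH2PO4, H2O/acetone, 0 °C to rt
Reagents that add atoms: potassium nitrosodisulfonate, [K+].[K+].[O]N(S(=O)(=O)[O-])S(=O)(=O)[O-]
Why: Teuber oxidation: the nitroxyl radical removes the phenolic hydrogen and a second equivalent delivers oxygen to the free para carbon, so the para-quinone should form.

Step 2
Reactants: 2 2,3-dimethoxy-1,4-benzoquinone
Product: 4 1,4-bis(benzyloxy)-2,3-dimethoxybenzene, via 2,3-dimethoxyhydroquinone 3 (not isolated)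
Conditions: Na2S2O4, Bu4NBr (cat.), THF/H2O, rt, argon; then KOH, BnBr (excess), rt
Reagents that add atoms: benzyl bromide, BrCc1ccccc1
Why: Reductive alkylation of a quinone: dithionite gives the air-sensitive hydroquinone, whose dianion is O-benzylated in the same flask under phase-transfer conditions (Williamson etherification).

Step 3
Reactants: 4 1,4-bis(benzyloxy)-2,3-dimethoxybenzene
Product: 5 1,4-bis(benzyloxy)-5-bromo-2,3-dimethoxybenzene
Conditions: NBS (1.0 equiv), MeCN, 0 °C, dark
Reagents that add atoms: N-bromosuccinimide, O=C1CCC(=O)N1Br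
Why: Electrophilic aromatic bromination of a tetraalkoxybenzene; the two free positions are equivalent by symmetry and the first bromine deactivates the ring toward a second.

Step 4
Reactants: 5 1,4-bis(benzyloxy)-5-bromo-2,3-dimethoxybenzene; 6 (2-tert-butoxy-2-oxoethyl)zinc bromide (BrZnCH2CO2t-Bu)
Product: 7 tert-butyl 2-[2,5-bis(benzyloxy)-3,4-dimethoxyphenyl]acetate
Conditions: Pd(dba)2 (cat.), P(t-Bu)3 (cat.), THF, rt
Reagents that add atoms: none
Why: Palladium-catalysed coupling of an aryl bromide with a Reformatsky reagent (Negishi-type α-arylation of a zinc ester enolate); it tolerates the benzyl ethers and should stop at monoarylation because the zinc enolate is too weakly basic to deprotonate the product.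

Step 5
Reactants: 7 tert-butyl 2-[2,5-bis(benzyloxy)-3,4-dimethoxyphenyl]acetate
Product: 8 2-[2,5-bis(benzyloxy)-3,4-dimethoxyphenyl]acetic acid
Conditions: CF3CO2H/CH2Cl2 (1:4), 0 °C to rt
Reagents that add atoms: none
Why: Acidolysis of the tert-butyl ester through the tert-butyl cation, which leaves as 2-methylpropene; aryl benzyl and methyl ethers should survive brief cold acid.

Step 6
Reactants: 8 2-[2,5-bis(benzyloxy)-3,4-dimethoxyphenyl]acetic acid; 9 (S)-4-benzyl-2-oxazolidinone
Product: 11 (4S)-4-benzyl-3-{2-[2,5-bis(benzyloxy)-3,4-dimethoxyphenyl]acetyl}-1,3-oxazolidin-2-one, via mixed pivalic anhydride 10 (not isolated)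
Conditions: t-BuCOCl, Et3N, THF, −20 to 0 °C; then 9, LiCl, rt
Reagents that add atoms: none
Why: N-Acylation of the oxazolidinone through the mixed pivalic anhydride with LiCl/Et3N activation; attack occurs at the less hindered arylacetyl carbonyl.

Step 7
Reactants: 11 (4S)-4-benzyl-3-{2-[2,5-bis(benzyloxy)-3,4-dimethoxyphenyl]acetyl}-1,3-oxazolidin-2-one; 12 propargyl bromide
Product: 14 (4S)-4-benzyl-3-{(2S)-2-[2,5-bis(benzyloxy)-3,4-dimethoxyphenyl]pent-4-ynoyl}-1,3-oxazolidin-2-one, via sodium Z-enolate 13 (not isolated)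
Conditions: NaN(SiMe3)2, THF, −78 °C; then 12, −78 to −45 °C; AcOH quench
Reagents that add atoms: none
Why: Evans alkylation: the chelated sodium Z-enolate is shielded on one face by the 4-benzyl group, so propargyl bromide should enter from the other face (SN2) and set the future C3 as 2S.

Step 8
Reactants: 14 (4S)-4-benzyl-3-{(2S)-2-[2,5-bis(benzyloxy)-3,4-dimethoxyphenyl]pent-4-ynoyl}-1,3-oxazolidin-2-one
Product: 15 (2S)-2-[2,5-bis(benzyloxy)-3,4-dimethoxyphenyl]pent-4-yn-1-ol
Conditions: LiBH4, MeOH (1 equiv), THF, 0 °C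
Reagents that add atoms: none
Why: Reductive removal of the auxiliary: LiBH4 attacks the exocyclic imide carbonyl and gives the primary alcohol without touching the stereocentre or the alkyne.

Step 9
Reactants: 15 (2S)-2-[2,5-bis(benzyloxy)-3,4-dimethoxyphenyl]pent-4-yn-1-ol
Product: 16 tert-butyl{[(2S)-2-[2,5-bis(benzyloxy)-3,4-dimethoxyphenyl]pent-4-yn-1-yl]oxy}dimethylsilane
Conditions: TBSCl, imidazole, DMF, rt
Reagents that add atoms: tert-butyldimethylsilyl chloride, CC(C)(C)[Si](C)(C)Cl
Why: Silyl ether formation at the primary alcohol, so that the hydroxyl cannot trap the ketene intermediate of step 14 as a lactone.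

Step 10
Reactants: 17 methyl 2-(benzyloxy)acetate; 18 methyl formate
Product: 20 methyl (2Z)-2-(benzyloxy)-3-methoxyprop-2-enoate, via sodium formyl ester enolate 19 (not isolated)
Conditions: NaH, THF, 0 °C to rt; then Me2SO4, DMF, rt
Reagents that add atoms: dimethyl sulfate, COS(=O)(=O)OC
Why: Crossed Claisen condensation with a non-enolisable formate gives the stabilised formyl ester enolate, and the hard methylating agent in a dipolar aprotic solvent should alkylate it on oxygen to the β-methoxyacrylate.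

Step 11
Reactants: 20 methyl (2Z)-2-(benzyloxy)-3-methoxyprop-2-enoate
Product: 21 (2Z)-2-(benzyloxy)-3-methoxyprop-2-enoic acid
Conditions: LiOH, THF/H2O, 0 °C to rt; then 1 M HCl to pH 3 at 0 °C
Reagents that add atoms: lithium hydroxide, [Li+].[OH-]
Why: Saponification of the methyl ester; the vinylogous carbonate enol ether is stable to cold dilute base and to brief acidification.

Step 12
Reactants: 21 (2Z)-2-(benzyloxy)-3-methoxyprop-2-enoic acid
Product: 22 (2Z)-2-(benzyloxy)-3-methoxyprop-2-enoyl chloride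
Conditions: (COCl)2, DMF (cat.), CH2Cl2, 0 °C to rt; used crude
Reagents that add atoms: oxalyl chloride, O=C(Cl)C(=O)Cl
Why: Acid chloride formation through the Vilsmeier-type chloroiminium catalyst, the usual preparation of β-alkoxyacryloyl chlorides.

Step 13
Reactants: 23 Cr(CO)6; 22 (2Z)-2-(benzyloxy)-3-methoxyprop-2-enoyl chloride
Product: 26 pentacarbonyl[(2Z)-2-(benzyloxy)-1,3-dimethoxyprop-2-en-1-ylidene]chromium, via disodium pentacarbonylchromate 24 (not isolated), via sodium acylchromate 25 (not isolated)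
Conditions: 23, NaC10H8 (2 equiv), THF, −78 °C to rt; then 22, −78 to 0 °C; solvent exchange; Me3OBF4, CH2Cl2, 0 °C
Reagents that add atoms: trimethyloxonium tetrafluoroborate, C[O+](C)C.F[B-](F)(F)F
Why: Acylation of the pentacarbonylchromate dianion by an acid chloride and O-methylation of the acylate with Me3OBF4, a known route to Fischer alkoxycarbene complexes; the places of the benzyloxy and methoxy groups are fixed by the skeleton of 22.

Step 14
Reactants: 26 pentacarbonyl[(2Z)-2-(benzyloxy)-1,3-dimethoxyprop-2-en-1-ylidene]chromium; 16 tert-butyl{[(2S)-2-[2,5-bis(benzyloxy)-3,4-dimethoxyphenyl]pent-4-yn-1-yl]oxy}dimethylsilane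
Product: 28 2-{(2S)-2-[2,5-bis(benzyloxy)-3,4-dimethoxyphenyl]-3-[(tert-butyldimethylsilyl)oxy]propyl}-5-(benzyloxy)-4,6-dimethoxyphenol, via tricarbonylchromium arene complex 27 (not isolated)
Conditions: 26 (1.5 equiv), THF (0.05 M), 60 °C, argon; then air, EtOAc, rt, SiO2 filtration
Reagents that add atoms: none
Why: Thermal loss of one CO from 26 opens a site on chromium, the terminal alkyne of 16 inserts into the Cr=C bond and a CO ligand is taken up to give a chromium-bound dienylketene, which closes ring A by 6π-electrocyclisation (new bonds C5–C6, C4a–C8a and C8–C8a) and tautomerises through the C8 hydrogen to the C8a phenol, held as Cr(CO)3 complex 27 until air frees 28. The closest known reaction is the Dötz benzannulation of alkenyl(methoxy)carbene chromium complexes with terminal alkynes, including α-alkoxyalkenyl complexes. The carbene carbon becomes C6 with its methoxy group, Cα brings the benzyl-protected C7 oxygen, Cβ brings C8–OMe and the inserted CO becomes C8a with a free hydroxyl, so the four oxygens of ring A arrive differentiated. The step needs the alkyne to insert with its substituted carbon next to the CO-derived carbon, which the steric bias of a terminal alkyne (hydrogen against a branched chain) secures, and it needs phenol formation to win over cyclopentannulation, for which a chromium methoxycarbene, an ether solvent and moderate temperature are chosen. No stereocentre is formed; C3 sits two bonds from the alkyne under neutral conditions and should keep its configuration.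

Step 15
Reactants: 28 2-{(2S)-2-[2,5-bis(benzyloxy)-3,4-dimethoxyphenyl]-3-[(tert-butyldimethylsilyl)oxy]propyl}-5-(benzyloxy)-4,6-dimethoxyphenol
Product: 29 2-{(2S)-2-[2,5-bis(benzyloxy)-3,4-dimethoxyphenyl]-3-hydroxypropyl}-5-(benzyloxy)-4,6-dimethoxyphenol
Conditions: HF·pyridine, pyridine/THF, 0 °C to rt
Reagents that add atoms: none
Why: Fluoride-mediated cleavage of the primary silyl ether under buffered, non-basic conditions that spare the electron-rich phenol from oxidation.

Step 16
Reactants: 29 2-{(2S)-2-[2,5-bis(benzyloxy)-3,4-dimethoxyphenyl]-3-hydroxypropyl}-5-(benzyloxy)-4,6-dimethoxyphenol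
Product: 30 (3S)-7-(benzyloxy)-3-[2,5-bis(benzyloxy)-3,4-dimethoxyphenyl]-6,8-dimethoxy-3,4-dihydro-2H-1-benzopyran
Conditions: PPh3, DIAD, THF (0.01 M), 0 °C to rt
Reagents that add atoms: none
Why: Intramolecular Mitsunobu etherification: the C8a phenol displaces the activated primary alcohol in a 6-exo-tet closure of O1–C2; substitution is at a primary carbon, so C3 is untouched.

Step 17
Reactants: 30 (3S)-7-(benzyloxy)-3-[2,5-bis(benzyloxy)-3,4-dimethoxyphenyl]-6,8-dimethoxy-3,4-dihydro-2H-1-benzopyran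
Product: 31 5-[(3S)-7-hydroxy-6,8-dimethoxy-3,4-dihydro-2H-1-benzopyran-3-yl]-2,3-dimethoxybenzene-1,4-diol
Conditions: H2 (1 atm), Pd/C, EtOAc/MeOH, rt; filtration under argon
Reagents that add atoms: none
Why: Hydrogenolysis of the three aryl benzyl ethers; methyl ethers, the chroman and the stereocentre are inert.

Step 18
Reactants: 31 5-[(3S)-7-hydroxy-6,8-dimethoxy-3,4-dihydro-2H-1-benzopyran-3-yl]-2,3-dimethoxybenzene-1,4-diol
Product: 32 5-[(3S)-7-hydroxy-6,8-dimethoxy-3,4-dihydro-2H-1-benzopyran-3-yl]-2,3-dimethoxycyclohexa-2,5-diene-1,4-dione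
Conditions: Ag2O (1.1 equiv), Na2SO4, Et2O/EtOAc, rt, short contact time
Reagents that add atoms: none
Why: Two-electron oxidation of a hydroquinone to the para-quinone; the ring B hydroquinone is oxidised far more easily than the ring A monophenol, and any ring A phenoxyl formed would be reduced back by remaining hydroquinone.

**Compound list**
1 | 2,3-dimethoxyphenol | COc1cccc(O)c1OC | starting material
2 | 2,3-dimethoxy-1,4-benzoquinone | COC1=C(OC)C(=O)C=CC1=O | intermediate
3 | 2,3-dimethoxybenzene-1,4-diol | COc1c(O)ccc(O)c1OC | intermediate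
4 | 1,4-bis(benzyloxy)-2,3-dimethoxybenzene | COc1c(OCc2ccccc2)ccc(OCc2ccccc2)c1OC | intermediate
5 | 1,4-bis(benzyloxy)-5-bromo-2,3-dimethoxybenzene | COc1c(OC)c(OCc2ccccc2)cc(Br)c1OCc1ccccc1 | intermediate
6 | (2-tert-butoxy-2-oxoethyl)zinc bromide | CC(C)(C)OC(=O)C[Zn]Br | starting material
7 | tert-butyl 2-[2,5-bis(benzyloxy)-3,4-dimethoxyphenyl]acetate | COc1c(OC)c(OCc2ccccc2)cc(CC(=O)OC(C)(C)C)c1OCc1ccccc1 | intermediate
8 | 2-[2,5-bis(benzyloxy)-3,4-dimethoxyphenyl]acetic acid | COc1c(OC)c(OCc2ccccc2)cc(CC(=O)O)c1OCc1ccccc1 | intermediate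
9 | (S)-4-benzyl-2-oxazolidinone | O=C1N[C@@H](Cc2ccccc2)CO1 | starting material
10 | 2-[2,5-bis(benzyloxy)-3,4-dimethoxyphenyl]acetic pivalic anhydride | COc1c(OC)c(OCc2ccccc2)cc(CC(=O)OC(=O)C(C)(C)C)c1OCc1ccccc1 | intermediate
11 | (4S)-4-benzyl-3-{2-[2,5-bis(benzyloxy)-3,4-dimethoxyphenyl]acetyl}-1,3-oxazolidin-2-one | COc1c(OC)c(OCc2ccccc2)cc(CC(=O)N2[C@@H](Cc3ccccc3)COC2=O)c1OCc1ccccc1 | intermediate
12 | propargyl bromide | C#CCBr | starting material
13 | sodium (1Z)-1-[(4S)-4-benzyl-2-oxo-1,3-oxazolidin-3-yl]-2-[2,5-bis(benzyloxy)-3,4-dimethoxyphenyl]ethen-1-olate | [Na+].COc1c(OC)c(OCc2ccccc2)cc(/C=C(\[O-])N2[C@@H](Cc3ccccc3)COC2=O)c1OCc1ccccc1 | intermediate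
14 | (4S)-4-benzyl-3-{(2S)-2-[2,5-bis(benzyloxy)-3,4-dimethoxyphenyl]pent-4-ynoyl}-1,3-oxazolidin-2-one | COc1c(OC)c(OCc2ccccc2)cc([C@H](CC#C)C(=O)N2[C@@H](Cc3ccccc3)COC2=O)c1OCc1ccccc1 | intermediate
15 | (2S)-2-[2,5-bis(benzyloxy)-3,4-dimethoxyphenyl]pent-4-yn-1-ol | COc1c(OC)c(OCc2ccccc2)cc([C@H](CC#C)CO)c1OCc1ccccc1 | intermediate
16 | tert-butyl{[(2S)-2-[2,5-bis(benzyloxy)-3,4-dimethoxyphenyl]pent-4-yn-1-yl]oxy}dimethylsilane | COc1c(OC)c(OCc2ccccc2)cc([C@H](CC#C)CO[Si](C)(C)C(C)(C)C)c1OCc1ccccc1 | intermediate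
17 | methyl 2-(benzyloxy)acetate | COC(=O)COCc1ccccc1 | starting material
18 | methyl formate | COC=O | starting material
19 | sodium 2-(benzyloxy)-3-methoxy-3-oxoprop-1-en-1-olate | [Na+].[O-]C=C(OCc1ccccc1)C(=O)OC | intermediate
20 | methyl (2Z)-2-(benzyloxy)-3-methoxyprop-2-enoate | CO/C=C(\OCc1ccccc1)C(=O)OC | intermediate
21 | (2Z)-2-(benzyloxy)-3-methoxyprop-2-enoic acid | CO/C=C(\OCc1ccccc1)C(=O)O | intermediate
22 | (2Z)-2-(benzyloxy)-3-methoxyprop-2-enoyl chloride | CO/C=C(\OCc1ccccc1)C(=O)Cl | intermediate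
23 | hexacarbonylchromium, Cr(CO)6 | O=C=[Cr](=C=O)(=C=O)(=C=O)(=C=O)=C=O | starting material
24 | disodium pentacarbonylchromate | [Na+].[Na+].O=C=[Cr-2](=C=O)(=C=O)(=C=O)=C=O | intermediate
25 | sodium pentacarbonyl[(2Z)-2-(benzyloxy)-3-methoxyprop-2-enoyl]chromate | [Na+].CO/C=C(\OCc1ccccc1)C(=O)[Cr-](=C=O)(=C=O)(=C=O)(=C=O)=C=O | intermediate
26 | pentacarbonyl[(2Z)-2-(benzyloxy)-1,3-dimethoxyprop-2-en-1-ylidene]chromium | CO/C=C(\OCc1ccccc1)C(OC)=[Cr](=C=O)(=C=O)(=C=O)(=C=O)=C=O | intermediate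
27 | tricarbonylchromium complex of phenol 28, chromium bound η6 to ring A | COc1c(OC)c(OCc2ccccc2)cc([C@H](Cc3cc(OC)c(OCc4ccccc4)c(OC)c3O)CO[Si](C)(C)C(C)(C)C)c1OCc1ccccc1.O=C=[Cr](=C=O)=C=O | intermediate
28 | 2-{(2S)-2-[2,5-bis(benzyloxy)-3,4-dimethoxyphenyl]-3-[(tert-butyldimethylsilyl)oxy]propyl}-5-(benzyloxy)-4,6-dimethoxyphenol | COc1c(OC)c(OCc2ccccc2)cc([C@H](Cc3cc(OC)c(OCc4ccccc4)c(OC)c3O)CO[Si](C)(C)C(C)(C)C)c1OCc1ccccc1 | intermediate
29 | 2-{(2S)-2-[2,5-bis(benzyloxy)-3,4-dimethoxyphenyl]-3-hydroxypropyl}-5-(benzyloxy)-4,6-dimethoxyphenol | COc1c(OC)c(OCc2ccccc2)cc([C@H](Cc3cc(OC)c(OCc4ccccc4)c(OC)c3O)CO)c1OCc1ccccc1 | intermediate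
30 | (3S)-7-(benzyloxy)-3-[2,5-bis(benzyloxy)-3,4-dimethoxyphenyl]-6,8-dimethoxy-3,4-dihydro-2H-1-benzopyran | COc1c(OC)c(OCc2ccccc2)cc([C@H]2COc3c(cc(OC)c(OCc4ccccc4)c3OC)C2)c1OCc1ccccc1 | intermediate
31 | 5-[(3S)-7-hydroxy-6,8-dimethoxy-3,4-dihydro-2H-1-benzopyran-3-yl]-2,3-dimethoxybenzene-1,4-diol | COc1c(OC)c(O)cc([C@H]2COc3c(cc(OC)c(O)c3OC)C2)c1O | intermediate
32 | 5-[(3S)-7-hydroxy-6,8-dimethoxy-3,4-dihydro-2H-1-benzopyran-3-yl]-2,3-dimethoxycyclohexa-2,5-diene-1,4-dione | COC1=C(OC)C(=O)C([C@H]2COc3c(cc(OC)c(O)c3OC)C2)=CC1=O | target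

**Count**
Total: 18 steps. Longest linear sequence: 14 steps (steps 1 to 9, then 14 to 18); the carbene branch is 4 steps (10 to 13).

**Steps most likely to fail**

Step 14. The β-methoxy group donates into the carbene carbon, so CO loss may be slow, and after alkyne insertion, ring closure without CO uptake (cyclopentannulation) may outrun ketene formation; this α,β-dialkoxyalkenyl pattern has no direct precedent in the benzannulation. Fallback: ring A is brought in as a ready-made arene and the pyran oxygen is joined to it last. Purchased 4-(benzyloxy)-3,5-dimethoxybenzaldehyde is brominated ortho to the formyl group (NBS, MeCN) to 4-(benzyloxy)-2-bromo-3,5-dimethoxybenzaldehyde F1, reduced (NaBH4, MeOH) to [4-(benzyloxy)-2-bromo-3,5-dimethoxyphenyl]methanol F2 and converted (PBr3, CH2Cl2, 0 °C) into 2-(benzyloxy)-4-bromo-5-(bromomethyl)-1,3-dimethoxybenzene F3. The fallback sets out from imide 11: its sodium enolate 13 is alkylated with F3 under the conditions of step 7, with the same facial control, to give (4S)-4-benzyl-3-{(2S)-3-[4-(benzyloxy)-2-bromo-3,5-dimethoxyphenyl]-2-[2,5-bis(benzyloxy)-3,4-dimethoxyphenyl]propanoyl}-1,3-oxazolidin-2-one F4. LiBH4 reduction as in step 8 gives (2S)-3-[4-(benzyloxy)-2-bromo-3,5-dimethoxyphenyl]-2-[2,5-bis(benzyloxy)-3,4-dimethoxyphenyl]propan-1-ol F5. Intramolecular palladium-catalysed aryl etherification of the bromide with the primary alcohol (Pd(OAc)2, 2-(di-tert-butylphosphino)-1,1'-binaphthyl, Cs2CO3, toluene, 80 °C) then closes O1–C8a, and the route is rejoined at chroman 30.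

Step 13. The strongly reducing dianion may transfer an electron to the conjugated acid chloride instead of attacking its carbonyl group, or the acylate may lose the acyl group before it is methylated. Fallback: the chromium–carbon bond is made in the classical direction, a vinyllithium onto Cr(CO)6, with the lithium placed by tin–lithium exchange so that regiochemistry is again fixed by the skeleton. Benzyl alcohol and methoxyacetyl chloride (pyridine, CH2Cl2) give benzyl 2-methoxyacetate F6. KN(SiMe3)2 and ClP(O)(OPh)2 (THF, −78 °C) trap the chelated ester enolate on oxygen as (Z)-1-(benzyloxy)-2-methoxyethenyl diphenyl phosphate F7. Pd(PPh3)4, Me3SnSnMe3 and LiCl (THF, reflux) give [(Z)-1-(benzyloxy)-2-methoxyethenyl]trimethylstannane F8, and MeLi (THF, −78 °C) gives [(E)-1-(benzyloxy)-2-methoxyethenyl]lithium F9. The fallback sets out from Cr(CO)6 23: F9 adds to it to give lithium pentacarbonyl[(2E)-2-(benzyloxy)-3-methoxyprop-2-enoyl]chromate F10, and Me3OBF4 gives pentacarbonyl[(2E)-2-(benzyloxy)-1,3-dimethoxyprop-2-en-1-ylidene]chromium F11, the geometric isomer of 26. F11 is used in step 14 in place of 26, since the enol ether geometry is lost on aromatisation, and the route is rejoined at phenol 28.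

Step 4. Oxidative addition of zerovalent palladium into the very electron-rich, ortho-alkoxy aryl bromide may be slow, so that reduction of the bromide or decay of the zinc enolate wins. Fallback: the fallback sets out from bromide 5; bromine–lithium exchange (n-BuLi, THF, −78 °C) gives [2,5-bis(benzyloxy)-3,4-dimethoxyphenyl]lithium F12, which opens ethylene oxide (BF3·OEt2, −78 °C) to 2-[2,5-bis(benzyloxy)-3,4-dimethoxyphenyl]ethan-1-ol F13. Oxidation of the primary alcohol (TEMPO cat., PhI(OAc)2, MeCN/H2O) gives the acid directly, and the route is rejoined at acid 8, bypassing steps 4 and 5.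

**Further compounds**
F1 | step 14 | 4-(benzyloxy)-2-bromo-3,5-dimethoxybenzaldehyde | COc1cc(C=O)c(Br)c(OC)c1OCc1ccccc1
F2 | step 14 | [4-(benzyloxy)-2-bromo-3,5-dimethoxyphenyl]methanol | COc1cc(CO)c(Br)c(OC)c1OCc1ccccc1
F3 | step 14 | 2-(benzyloxy)-4-bromo-5-(bromomethyl)-1,3-dimethoxybenzene | COc1cc(CBr)c(Br)c(OC)c1OCc1ccccc1
F4 | step 14 | (4S)-4-benzyl-3-{(2S)-3-[4-(benzyloxy)-2-bromo-3,5-dimethoxyphenyl]-2-[2,5-bis(benzyloxy)-3,4-dimethoxyphenyl]propanoyl}-1,3-oxazolidin-2-one | COc1c(OC)c(OCc2ccccc2)cc([C@H](Cc3cc(OC)c(OCc4ccccc4)c(OC)c3Br)C(=O)N3[C@@H](Cc4ccccc4)COC3=O)c1OCc1ccccc1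
F5 | step 14 | (2S)-3-[4-(benzyloxy)-2-bromo-3,5-dimethoxyphenyl]-2-[2,5-bis(benzyloxy)-3,4-dimethoxyphenyl]propan-1-ol | COc1c(OC)c(OCc2ccccc2)cc([C@H](Cc3cc(OC)c(OCc4ccccc4)c(OC)c3Br)CO)c1OCc1ccccc1
F6 | step 13 | benzyl 2-methoxyacetate | COCC(=O)OCc1ccccc1
F7 | step 13 | (Z)-1-(benzyloxy)-2-methoxyethenyl diphenyl phosphate | CO/C=C(/OCc1ccccc1)OP(=O)(Oc1ccccc1)Oc1ccccc1
F8 | step 13 | [(Z)-1-(benzyloxy)-2-methoxyethenyl]trimethylstannane | CO/C=C(/OCc1ccccc1)[Sn](C)(C)C
F9 | step 13 | [(E)-1-(benzyloxy)-2-methoxyethenyl]lithium | CO/C=C(/OCc1ccccc1)[Li]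
F10 | step 13 | lithium pentacarbonyl[(2E)-2-(benzyloxy)-3-methoxyprop-2-enoyl]chromate | [Li+].CO/C=C(/OCc1ccccc1)C(=O)[Cr-](=C=O)(=C=O)(=C=O)(=C=O)=C=O
F11 | step 13 | pentacarbonyl[(2E)-2-(benzyloxy)-1,3-dimethoxyprop-2-en-1-ylidene]chromium | CO/C=C(/OCc1ccccc1)C(OC)=[Cr](=C=O)(=C=O)(=C=O)(=C=O)=C=O
F12 | step 4 | [2,5-bis(benzyloxy)-3,4-dimethoxyphenyl]lithium | COc1c(OC)c(OCc2ccccc2)cc([Li])c1OCc1ccccc1
F13 | step 4 | 2-[2,5-bis(benzyloxy)-3,4-dimethoxyphenyl]ethan-1-ol | COc1c(OC)c(OCc2ccccc2)cc(CCO)c1OCc1ccccc1
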